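J, the reagent, stands on the left of every step, so you can read each fraction below against the J spent per Z charged, however J arrives.

| flask | Z | J | time | remark |
|---|---|---|---|---|
| dusk | 10 mM | 5.00 mM (in portions, 2) | 10 min | the portions of J follow each other after 6.0 s, the first at the start |
| winter | 10 mM | 10.0 mM (in portions, 2) | 10 min | the portions of J follow each other after 6.0 s, the first at the start |
| spring | 10 mM | 20.0 mM (in portions, 2) | 10 min | the portions of J follow each other after 6.0 s, the first at the start |
| summer | 10 mM | 40.0 mM (in portions, 2) | 10 min | the portions of J follow each other after 6.0 s, the first at the start |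

    Z + J → G + Q (k1 = 9.50 M⁻¹ s⁻¹)
    J + G → J.G (k2 = 1.37 M⁻¹ s⁻¹)
    Z + J → X + Q (k3 = 3.48 M⁻¹ s⁻¹)
    J + G → L + Q (k4 = 0.318 M⁻¹ s⁻¹)
    J + X → L + Q (k5 = 4.52 M⁻¹ s⁻¹)

* amount of G at the end, in percent of the Z charged for dusk, winter, spring, summer, in this order
* the shape of the row from first to last (hardly changes / rises all the way / rises, then falls / falls, then rises / falls all the way)

- "hardly changes" means that all values lie within two and a half points (for a concentration: within two and a half percent of the largest)
- run time (dusk): 10 min

**The start.** Write z, g and x for Z, G and X as fractions of the Z charged. Let θ be the running time integral of J, multiplied by the summed constant of the two Z steps, 13.0 M⁻¹ s⁻¹. Then z = e^(−θ). At first, each J spent on Z goes to G with the share s = 0.732, which comes from a selectivity factor k1/k3 of 2.73. G is lost more slowly than Z, at the relative speed ρ = 0.130, so dg/dθ = sz − ρg.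

**The crest.** The curve tops out where sz = ρg, which falls at θ = 2.34. There z is 9.59%, g is 54.0% and x is 14.2%. Each Z consumed costs one J, and each G or X carried on costs another. That gives the crest charge, the J spent per Z charged at the top of g: 1.13.

**The far end.** Past the crest, g slides towards zero at 2.00 J per Z. Spring charges just that, so late on, with z small, the J left equals g plus x. The reciprocal of g then climbs at least at (k2 + k4) times the Z charged, which puts g below 9.87% at 10 min. Summer keeps a surplus of 20.0 mM if the adducts take their full J. That makes G's loss pseudo-first-order, with a time 0.494 min, far shorter than the run.

**My call.** Dusk and winter charge 0.500 and 1.00 J per Z, both below the crest charge, so the row goes rises, then falls. My reckoning gives no height for dusk or winter.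

**The forecast.** It reads 32.9%, 52.8%, 8.4% and 0%, shape rises, then falls, and starts from this: "The portioning drops out".

**The flask.** The row comes out at 32.9%, 52.8%, 8.39% and 0%, shape rises, then falls, and it turns at 11 mM of J. The crest charge, put on this Z, is 11.3 mM. Use its z as a marker on winter: Z left there is 16%, more than the 9.59% at the crest, so winter stopped on the rising side. Winter's G stands 1.2 percentage points under the crest height.

All constants are invented; the result is computed.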